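**Plan**
1. Retrosynthesis: first the five O-benzyl bonds are cut. Then, in one operation, the interflavan bond C4(upper)–C8(lower) and the ring C bond C2–C3 of the upper flavan are cut, giving tri-O-benzyl-(−)-epiafzelechin and an acyclic α-acetoxy benzyl aryl ether. That ether is cut at the acetal C–OAc/C–H (ester reduction), the ester C–O and the vinyl C=C.
2. Enabling feature: upper C4 is benzylic to ring A, ortho to O1 and para to the 7-oxygen. A vinyl group on ring A is therefore a polarised π-nucleophile whose terminal carbon (future C3H2) can close onto an oxocarbenium carbon (future C2) carried on O1, and the C4 cation that results is stabilised enough to be intercepted by C8 of the phloroglucinol-type ring A of the lower unit.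
3. Forward: ring A of the upper unit receives the vinyl group (C4=C3), then the O-aroyl group, then O–CH(OAc)Ar (C2 with ring B). Ring C arises by C2–C3 closure, the C4 cation is joined to C8 of the lower unit, and debenzylation ends the route.
4. Stereochemistry: lower C2/C3 come from (−)-epiafzelechin. Upper C2 is set by catalyst control in an enantioconvergent ionisation/closure of the racemic acetal. Upper C4 is set by substrate control, by attack anti to the 2-aryl group on a cation reached from both C4-epimeric acetates.

Key step: step 5

Assumption: (−)-epiafzelechin is bought as the enantiopure natural flavan-3-ol, and its two stereocenters are carried through unchanged.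

**Route**

Step 1
Reactants: 1 (−)-epiafzelechin, (2R,3R)-2-(4-hydroxyphenyl)chroman-3,5,7-triol
Product: 2 5,7,4'-tri-O-benzyl-(−)-epiafzelechin, (2R,3R)-5,7-bis(benzyloxy)-2-[4-(benzyloxy)phenyl]chroman-3-ol
Conditions: BnBr (3.3 equiv), K2CO3, DMF, 0 °C to rt
Reagents that add atoms: benzyl bromide, BrCc1ccccc1
Why: Williamson etherification in which carbonate deprotonates only the three phenols, so the secondary 3-OH should stay free and C2/C3 are untouched, as in the phenol-selective benzylation of catechin and epicatechin.

Step 2
Reactants: 3 4-(benzyloxy)-2-hydroxybenzaldehyde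
Product: 4 5-(benzyloxy)-2-vinylphenol
Conditions: Ph3PCH3Br (2.5 equiv), KOtBu (2.5 equiv), THF, 0 °C to rt
Reagents that add atoms: methyltriphenylphosphonium bromide, C[P+](c1ccccc1)(c1ccccc1)c1ccccc1.[Br-]
Why: Wittig methylenation with excess ylide tolerates the phenoxide and should turn the salicylaldehyde into the 2-vinylphenol, which places the future C4 and C3 on ring A; no stereocenter is formed.

Step 3
Reactants: 4 5-(benzyloxy)-2-vinylphenol; 5 4-(benzyloxy)benzoyl chloride
Product: 6 5-(benzyloxy)-2-vinylphenyl 4-(benzyloxy)benzoate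
Conditions: Et3N, DMAP (cat.), CH2Cl2, 0 °C
Reagents that add atoms: none
Why: DMAP-catalysed O-acylation of the phenol with the acid chloride should form the O1–C2 bond at the ester oxidation level and bring in ring B; no stereocenter is formed.

Step 4
Reactants: 6 5-(benzyloxy)-2-vinylphenyl 4-(benzyloxy)benzoate
Product: 8 racemic [5-(benzyloxy)-2-vinylphenoxy][4-(benzyloxy)phenyl]methyl acetate, via aluminium hemiacetal 7 (not isolated)
Conditions: iBu2AlH, CH2Cl2, −78 °C; then pyridine, DMAP, Ac2O, −78 to −20 °C; filtration through Et3N-deactivated silica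
Reagents that add atoms: acetic anhydride, CC(=O)OC(C)=O
Why: Reductive acetylation of an ester, in which one hydride adds at −78 °C and the tetrahedral aluminium hemiacetal is acetylated in the flask before it can collapse, should give the α-acetoxy ether; it is racemic, which does not matter because its acetal carbon is planarised in step 5.

Step 5
Reactants: 8 racemic [5-(benzyloxy)-2-vinylphenoxy][4-(benzyloxy)phenyl]methyl acetate; 2 5,7,4'-tri-O-benzyl-(−)-epiafzelechin
Product: 12 (2R,3R)-5,7-bis(benzyloxy)-2-[4-(benzyloxy)phenyl]-8-{(2S,4R)-7-(benzyloxy)-2-[4-(benzyloxy)phenyl]chroman-4-yl}chroman-3-ol, via aryloxocarbenium ion 9 (not isolated), via flavan-4-yl cation 10 (not isolated), via flavan-4-yl acetate 11 (not isolated)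
Conditions: imidodiphosphorimidate acid [two like-configured 3,3'-bis(3,5-bis(trifluoromethyl)phenyl)-1,1'-bi-2-naphthol units on a P–N–P core, both imido nitrogens triflylated] (5 mol %, of the enantiomeric series that gives 10), CH2Cl2 (0.02 M), −78 °C; then 2 (3 equiv), Me3SiOTf (0.3 equiv), −78 °C; aq. NaHCO3
Reagents that add atoms: none
Why: Proposed new method: the chiral acid protonates the acetate carbonyl of racemic 8 and expels acetic acid (a far better leaving group than the electron-rich aryloxide), so both enantiomers converge on the planar aryloxocarbenium ion 9 held as a contact ion pair with the confined chiral anion; the closest known reaction types are the imidodiphosphorimidate-catalysed asymmetric Prins cyclisation of aldehydes with homoallylic alcohols and the segment-coupling Prins cyclisation of α-acetoxy ethers, here extended to a phenol-derived oxocarbenium ion and a styrene π-nucleophile. The terminal vinyl carbon (future C3) attacks C2 in a 6-endo-trig cation–olefin closure of ring C through a half-chair, polarised in the Markovnikov sense because the developing C4 cation 10 is benzylic, ortho to O1 and para to the 7-benzyloxy group, which also disfavours a 5-exo closure through a primary cation. The new C2 stereocenter is set under catalyst control by the face of 9 that the chiral anion leaves open (the sense of induction is not predictable in advance; whichever enantiomer of the acid delivers 2S is used), and cation 10 is parked by acetate return as the C4-epimeric acetates 11 with release of the acid. In the second stage Me3SiOTf re-ionises both epimers of 11 to the single cation 10, and C8 of 2 attacks it along the axial trajectory anti to the pseudo-equatorial 2-aryl group, which should set C4 as 4R (2,4-trans) under substrate control, in line with the known Lewis-acid C4–C8 couplings of 4-acyloxy- and 4-alkoxyflavans with benzylated flavan-3-ols. The step needs acetate-over-aryloxide ionisation, ring closure ahead of intermolecular arylation of 9, and C8-over-C6 mono-alkylation of 2; these are secured by the leaving-group difference, by adding 2 only after the closure, and by the higher nucleophilicity of C8 in 5,7-di-O-benzyl flavan-3-ols together with the excess of 2.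

Step 6
Reactants: 12 (2R,3R)-5,7-bis(benzyloxy)-2-[4-(benzyloxy)phenyl]-8-{(2S,4R)-7-(benzyloxy)-2-[4-(benzyloxy)phenyl]chroman-4-yl}chroman-3-ol
Product: 13 (2R,3R)-8-[(2S,4R)-7-hydroxy-2-(4-hydroxyphenyl)chroman-4-yl]-2-(4-hydroxyphenyl)chroman-3,5,7-triol
Conditions: H2 (1 atm), Pd(OH)2 on carbon, THF/MeOH/H2O, rt
Reagents that add atoms: none
Why: Catalytic hydrogenolysis of the five aryl benzyl ethers, the usual last step for benzyl-protected proanthocyanidins, should leave the C2–O1 bonds, the C4–C8 bond and all four stereocenters intact under neutral conditions at room temperature.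

**Compound list**
1 | (−)-epiafzelechin, (2R,3R)-2-(4-hydroxyphenyl)chroman-3,5,7-triol | Oc1cc(O)c2c(c1)O[C@H](c1ccc(O)cc1)[C@H](O)C2 | starting material
2 | (2R,3R)-5,7-bis(benzyloxy)-2-[4-(benzyloxy)phenyl]chroman-3-ol | C(c1ccccc1)Oc1cc(OCc3ccccc3)c2c(c1)O[C@H](c1ccc(OCc3ccccc3)cc1)[C@H](O)C2 | intermediate
3 | 4-(benzyloxy)-2-hydroxybenzaldehyde | O=Cc1ccc(OCc2ccccc2)cc1O | starting material
4 | 5-(benzyloxy)-2-vinylphenol | C=Cc1ccc(OCc2ccccc2)cc1O | intermediate
5 | 4-(benzyloxy)benzoyl chloride | O=C(Cl)c1ccc(OCc2ccccc2)cc1 | starting material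
6 | 5-(benzyloxy)-2-vinylphenyl 4-(benzyloxy)benzoate | C=Cc1ccc(OCc2ccccc2)cc1OC(=O)c1ccc(OCc2ccccc2)cc1 | intermediate
7 | O-(diisobutylaluminio) hemiacetal of 6, [5-(benzyloxy)-2-vinylphenoxy][4-(benzyloxy)phenyl]methoxy(diisobutyl)aluminium, racemic | C=Cc1ccc(OCc2ccccc2)cc1OC(O[Al](CC(C)C)CC(C)C)c1ccc(OCc2ccccc2)cc1 | intermediate
8 | [5-(benzyloxy)-2-vinylphenoxy][4-(benzyloxy)phenyl]methyl acetate, racemic | C=Cc1ccc(OCc2ccccc2)cc1OC(OC(C)=O)c1ccc(OCc2ccccc2)cc1 | intermediate
9 | [5-(benzyloxy)-2-vinylphenyl][4-(benzyloxy)benzylidene]oxonium (aryloxocarbenium ion) | C=Cc1ccc(OCc2ccccc2)cc1[O+]=Cc1ccc(OCc2ccccc2)cc1 | intermediate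
10 | (2S)-7-(benzyloxy)-2-[4-(benzyloxy)phenyl]chroman-4-ylium (flavan-4-yl cation) | C(c1ccccc1)Oc1ccc([C@@H]2C[CH+]c3ccc(OCc4ccccc4)cc3O2)cc1 | intermediate
11 | (2S)-7-(benzyloxy)-2-[4-(benzyloxy)phenyl]chroman-4-yl acetate, both C4 epimers | C(c1ccccc1)Oc1ccc([C@@H]2CC(OC(C)=O)c3ccc(OCc4ccccc4)cc3O2)cc1 | intermediate
12 | (2R,3R)-5,7-bis(benzyloxy)-2-[4-(benzyloxy)phenyl]-8-{(2S,4R)-7-(benzyloxy)-2-[4-(benzyloxy)phenyl]chroman-4-yl}chroman-3-ol | C(c1ccccc1)Oc1ccc([C@@H]2C[C@@H](c3c(OCc5ccccc5)cc(OCc5ccccc5)c4c3O[C@H](c3ccc(OCc5ccccc5)cc3)[C@H](O)C4)c3ccc(OCc5ccccc5)cc3O2)cc1 | intermediate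
13 | (2R,3R)-8-[(2S,4R)-7-hydroxy-2-(4-hydroxyphenyl)chroman-4-yl]-2-(4-hydroxyphenyl)chroman-3,5,7-triol | Oc1ccc([C@@H]2C[C@@H](c3c(O)cc(O)c4c3O[C@H](c3ccc(O)cc3)[C@H](O)C4)c3ccc(O)cc3O2)cc1 | target

Total step count: 6. Longest linear sequence: 5 steps (3 → 4 → 6 → 8 → 12 → 13; step 1 runs in parallel).

**Steps most likely to fail**

Step 5. The risks are poor enantioface discrimination in the ring closure, intermolecular arylation or oligomerisation of the styrene ahead of cyclisation, and weak facial selectivity at C4. The fallback uses known chemistry without any C2–C3 closure; it sets out from 2 and comes back at 12. Purchased (2S)-liquiritigenin, Oc1ccc([C@@H]2CC(=O)c3ccc(O)cc3O2)cc1, is dibenzylated under neutral Mitsunobu conditions (BnOH, PPh3, DIAD, THF, 0 °C), which avoid the base-induced opening to the chalcone that would racemise C2, to give (2S)-7-(benzyloxy)-2-[4-(benzyloxy)phenyl]chroman-4-one F1. Reduction with NaBH4 (MeOH/THF, 0 °C) should give the 2,4-cis alcohol (2S,4S)-7-(benzyloxy)-2-[4-(benzyloxy)phenyl]chroman-4-ol F2. BF3·OEt2 (CH2Cl2, −78 to −40 °C) with excess 2 ionises F2 to the same cation 10, which is arylated at C8 of 2 to give 12; this is the established flavan-4-ol Friedel–Crafts route to 4-arylflavans.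

Step 4. The risks are collapse of the tetrahedral aluminium hemiacetal to aldehyde and aluminium phenoxide before acetylation (the aryloxide is a better leaving group than an alkoxide), and hydrolysis of the acetal on silica. The fallback sets out from 4 and comes back at 8 with no hydride step. Purchased 4-(benzyloxy)benzaldehyde is treated with acetyl chloride (cat. ZnCl2, CH2Cl2, 0 °C) to give chloro[4-(benzyloxy)phenyl]methyl acetate F3. F3 then alkylates the phenol oxygen of 4 (iPr2NEt, CH2Cl2, −40 °C) to give 8 directly, following the O-alkylation of phenols with 1-chloroalkyl esters used for acyloxyalkyl aryl ethers.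

Step 6. The risks are hydrogenolytic opening of the benzylic C2–O1 bonds and incomplete removal of the five benzyl groups. The fallback goes from 12 to 13 by Lewis-acid debenzylation instead of hydrogenolysis: BCl3 with pentamethylbenzene as benzyl-cation scavenger (CH2Cl2, −78 °C), where the low temperature and aprotic medium should spare the interflavan bond. It makes no new compound.

**Further compounds**
F1 | step 5 | (2S)-7-(benzyloxy)-2-[4-(benzyloxy)phenyl]chroman-4-one | C(c1ccccc1)Oc1ccc([C@@H]2CC(=O)c3ccc(OCc4ccccc4)cc3O2)cc1
F2 | step 5 | (2S,4S)-7-(benzyloxy)-2-[4-(benzyloxy)phenyl]chroman-4-ol | C(c1ccccc1)Oc1ccc([C@@H]2C[C@H](O)c3ccc(OCc4ccccc4)cc3O2)cc1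
F3 | step 4 | chloro[4-(benzyloxy)phenyl]methyl acetate | CC(=O)OC(Cl)c1ccc(OCc2ccccc2)cc1
F0 | step 6 | none | none
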